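**Retrosynthetic overview**
- Only one ring is made, the oxane, and it is made last. The C1–O bond comes from a 2-hydroxy-p-quinone methide of ring A, which comes from the o-quinone, which comes from the open-chain catechol (3R,5S)-syn-diol. Diols of this type co-occur with the target in ginger.
- The syn-diol comes from 1,3-syn reduction of the (5S)-5-hydroxy-3-ketone.
- The hydroxy ketone comes from regio- and enantioselective hydrogenation of the C5 ketone of a 1-ene-3,5-dione, followed by C=C saturation in the same pot. The C1=C2 bond is what tells the two ketones apart.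
- The enedione comes from boron-templated condensation of 5-hydroxyvanillin with a 2,4-diketone. That diketone comes from Claisen condensation of zingerone with ethyl acetate. No protecting groups are used.

Assumption: the chain is numbered C1 (on ring A, the 3,4-dihydroxy-5-methoxyphenyl ring) to C7 (on ring B, the 4-hydroxy-3-methoxyphenyl ring). The SMILES decodes as the (2S,4S,6S)-oxane (1S,3S,5S on the chain), with aryl and arylethyl cis (both equatorial) and the hydroxyl trans to both (axial). β-Diketones are drawn as diketo tautomers.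

**Step 1**
Reactants: 1 zingerone, 4-(4-hydroxy-3-methoxyphenyl)butan-2-one; 2 ethyl acetate
Product: 3 6-(4-hydroxy-3-methoxyphenyl)hexane-2,4-dione
Conditions: NaH (3.5 equiv), 2 (5 equiv), THF, reflux, 6 h; then 1 M HCl
Reagents that add atoms: none
Why: Crossed Claisen condensation, in which the phenol sits as an inert phenoxide, acylation at the methyl-side enolate is pulled through by formation of the less substituted, more stable β-diketonate while the branched isomer reverts by retro-Claisen, and no stereocenter is formed.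

**Step 2**
Reactants: 3 6-(4-hydroxy-3-methoxyphenyl)hexane-2,4-dione; 4 5-hydroxyvanillin, 3,4-dihydroxy-5-methoxybenzaldehyde
Product: 5 (1E)-1-(3,4-dihydroxy-5-methoxyphenyl)-7-(4-hydroxy-3-methoxyphenyl)hept-1-ene-3,5-dione
Conditions: B2O3 (1.2 equiv), B(OnBu)3 (3 equiv), n-BuNH2 (0.3 equiv), EtOAc, 75 °C, 5 h; then 1 M HCl, 50 °C
Reagents that add atoms: none
Why: Pabon-type boron-templated vinylogous aldol condensation, in which boron ties up the diketone (blocking Knoevenagel attack at the central CH2) and the catechol of 4, so the amine-catalysed condensation occurs at the unhindered terminal CH3 as in the known preparations of dehydrogingerdiones and dihydrocurcumin, and dehydration gives the conjugated E-alkene.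

**Step 3**
Reactants: 5 (1E)-1-(3,4-dihydroxy-5-methoxyphenyl)-7-(4-hydroxy-3-methoxyphenyl)hept-1-ene-3,5-dione
Product: 7 (5S)-1-(3,4-dihydroxy-5-methoxyphenyl)-5-hydroxy-7-(4-hydroxy-3-methoxyphenyl)heptan-3-one, via hydroxy enone 6 (not isolated)
Conditions: [RuCl(p-cymene)((S)-BINAP)]Cl (1 mol%), H2 (50 atm), degassed MeOH, 40 °C, to full conversion of 5 (HPLC); vent; then Pd/C (10 wt% Pd, 5 mol%), H2 (1 atm), rt, 2 h
Reagents that add atoms: none
Why: Noyori asymmetric hydrogenation of a β-diketone followed by heterogeneous alkene hydrogenation, in which hydride goes to the chelated, non-conjugated and more electrophilic C5 ketone rather than the electron-rich cinnamoyl C3 ketone (as 1-phenylbutane-1,3-dione is reduced only at its alkyl ketone), (S)-BINAP sets 5S in the same sense that gives (S)-3-hydroxybutanoate from acetoacetate, and Pd/C at 1 atm then saturates only C1=C2.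

**Step 4**
Reactants: 7 (5S)-1-(3,4-dihydroxy-5-methoxyphenyl)-5-hydroxy-7-(4-hydroxy-3-methoxyphenyl)heptan-3-one
Product: 8 (3R,5S)-1-(3,4-dihydroxy-5-methoxyphenyl)-7-(4-hydroxy-3-methoxyphenyl)heptane-3,5-diol (syn)
Conditions: Et2BOMe (4 equiv), THF/MeOH 4:1, −78 °C, 30 min; NaBH4 (2 equiv), −78 °C, 4 h; AcOH, then repeated MeOH co-evaporation (no peroxide work-up)
Reagents that add atoms: none
Why: Narasaka–Prasad reduction, in which boron chelates the C5 oxygen and the C3 carbonyl into a half-chair with the C5 substituent pseudo-equatorial and external hydride attacks axially, giving the 1,3-syn diol and thus 3R, while the phenols only exchange reversibly with boron.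

**Step 5**
Reactants: 8 (3R,5S)-1-(3,4-dihydroxy-5-methoxyphenyl)-7-(4-hydroxy-3-methoxyphenyl)heptane-3,5-diol
Product: 11 (2S,4S,6S)-2-(3,4-dihydroxy-5-methoxyphenyl)-6-[2-(4-hydroxy-3-methoxyphenyl)ethyl]oxan-4-ol, via o-quinone 9 (not isolated), via p-quinone methide 10 (not isolated)
Conditions: Ag2O (1.05 equiv), 4 Å MS, dry THF (5 mM), Ar, dark, 0 °C, 20 min; filter through Celite; then camphorsulfonic acid (10 mol%), 35 °C, 6 h
Reagents that add atoms: none
Why: Proposed new method: Ag2O takes two electrons only from the catechol of ring A (its oxidation potential lies well below that of the guaiacol ring B, and secondary alcohols are untouched) to give o-quinone 9, acid-catalysed vinylogous enolisation moves a C1 hydrogen to oxygen to give the 2-hydroxy-p-quinone methide 10, and the C5 hydroxyl adds to C1 (six-membered closure, whereas the C3 hydroxyl could only form an oxetane) with rearomatisation to the catechol through a chair that has aryl and arylethyl equatorial and the C3 hydroxyl of the syn-diol axial, the p-hydroxybenzyl ether staying reversible under the acid so that the 2,6-cis (1S) isomer is also the thermodynamic product; the closest known reaction types are the oxidative o-quinone to p-quinone methide closures of carnosic acid to carnosol and of demethylsalvicanol to brussonol, and the DDQ closure of 1,3-diarylpropanes to flavans.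

**Compound list**
1 | zingerone, 4-(4-hydroxy-3-methoxyphenyl)butan-2-one | CC(=O)CCc1ccc(O)c(OC)c1 | starting material
2 | ethyl acetate | CCOC(C)=O | starting material
3 | 6-(4-hydroxy-3-methoxyphenyl)hexane-2,4-dione | CC(=O)CC(=O)CCc1ccc(O)c(OC)c1 | intermediate
4 | 5-hydroxyvanillin, 3,4-dihydroxy-5-methoxybenzaldehyde | O=Cc1cc(O)c(O)c(OC)c1 | starting material
5 | (1E)-1-(3,4-dihydroxy-5-methoxyphenyl)-7-(4-hydroxy-3-methoxyphenyl)hept-1-ene-3,5-dione | O=C(/C=C/c1cc(O)c(O)c(OC)c1)CC(=O)CCc1ccc(O)c(OC)c1 | intermediate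
6 | (1E,5S)-1-(3,4-dihydroxy-5-methoxyphenyl)-5-hydroxy-7-(4-hydroxy-3-methoxyphenyl)hept-1-en-3-one | COc1cc(CC[C@H](O)CC(=O)/C=C/c2cc(O)c(O)c(OC)c2)ccc1O | intermediate (not isolated)
7 | (5S)-1-(3,4-dihydroxy-5-methoxyphenyl)-5-hydroxy-7-(4-hydroxy-3-methoxyphenyl)heptan-3-one | COc1cc(CC[C@H](O)CC(=O)CCc2cc(O)c(O)c(OC)c2)ccc1O | intermediate
8 | (3R,5S)-1-(3,4-dihydroxy-5-methoxyphenyl)-7-(4-hydroxy-3-methoxyphenyl)heptane-3,5-diol | COc1cc(CC[C@H](O)C[C@H](O)CCc2cc(O)c(O)c(OC)c2)ccc1O | intermediate
9 | 5-[(3R,5S)-3,5-dihydroxy-7-(4-hydroxy-3-methoxyphenyl)heptyl]-3-methoxycyclohexa-3,5-diene-1,2-dione | COc1cc(CC[C@H](O)C[C@H](O)CCC2=CC(=O)C(=O)C(OC)=C2)ccc1O | intermediate (not isolated)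
10 | 4-[(3R,5S)-3,5-dihydroxy-7-(4-hydroxy-3-methoxyphenyl)heptylidene]-2-hydroxy-6-methoxycyclohexa-2,5-dien-1-one | COc1cc(CC[C@H](O)C[C@H](O)CC=C2C=C(O)C(=O)C(OC)=C2)ccc1O | intermediate (not isolated)
11 | (2S,4S,6S)-2-(3,4-dihydroxy-5-methoxyphenyl)-6-[2-(4-hydroxy-3-methoxyphenyl)ethyl]oxan-4-ol | COc1cc(CC[C@H]2C[C@H](O)C[C@@H](c3cc(O)c(O)c(OC)c3)O2)ccc1O | target

**Total step count:** 5. **Longest linear sequence:** 5 (1 → 3 → 5 → 7 → 8 → 11).

**Steps most likely to fail**

**Step 5.**
- The tautomerisation of 9 to 10 may be slower than quinone dimerisation or coupling with the ring B phenol.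
- The C3 hydroxyl may add to the quinone ring to give a chroman.
- Compound 10 may slip to the styrene.
- The fallback gives up the oxidative closure for the redox-neutral conjugate-addition branch of the same biogenesis. It sets out from 6, isolated by stopping step 3 after the ruthenium stage.
- Camphorsulfonic acid (10 mol%) in CH2Cl2/THF closes the C5 hydroxyl onto C1 of the enone. This 6-endo oxa-Michael addition under thermodynamic 2,6-cis control gives (2S,6S)-2-(3,4-dihydroxy-5-methoxyphenyl)-6-[2-(4-hydroxy-3-methoxyphenyl)ethyl]oxan-4-one F1.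
- LiBH(s-Bu)3 (6 equiv, three of them consumed by the phenols), THF, −78 °C then attacks from the equatorial face and gives the axial alcohol. The fallback comes back to the route at 11.

**Step 3.**
- Hydride may not discriminate C5 from C3.
- Early C=C reduction would erase the difference between the two ketones and erode the ee.
- Over-reduction would give the anti-diol, and acid could close 6 prematurely.
- The fallback removes the regiochemical question. It sets out from 5, which Pd/C and H2 (1 atm, MeOH) take to 1-(3,4-dihydroxy-5-methoxyphenyl)-7-(4-hydroxy-3-methoxyphenyl)heptane-3,5-dione F2.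
- Exhaustive hydrogenation with [RuCl(p-cymene)((S)-BINAP)]Cl (H2 100 atm, MeOH, 50 °C) reduces both ketones in the same sense. It gives the anti-(3S,5S)-diol F3, whichever ketone reacts first.
- The conditions of step 5 carry F3 through the anti-series o-quinone F4 and the anti-series p-quinone methide F5 to the all-equatorial (2S,4R,6S)-oxan-4-ol F6.
- Mitsunobu inversion (PPh3, DIAD, 4-nitrobenzoic acid, THF, 0 °C to rt; the carboxylic acid outcompetes the phenols) gives the axial (2S,4S,6S)-oxan-4-yl 4-nitrobenzoate F7.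
- K2CO3 in MeOH under Ar returns to the route at 11.

**Step 2.**
- The free catechol of 4 may sequester boron, oxidise, or lower the reactivity of the aldehyde.
- The fallback masks the catechol with a group that the existing Pd/C stage removes, so no separate deprotection step is added. It sets out from 4.
- Ph2CCl2 (1.2 equiv, diphenyl ether, 170 °C) converts 4 into 7-methoxy-2,2-diphenyl-1,3-benzodioxole-5-carbaldehyde F8.
- Condensation with 3 under the step 2 conditions gives the ketal enedione F9.
- The ruthenium stage of step 3 gives the ketal (5S)-hydroxy enone F10.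
- The Pd/C stage saturates the alkene to the ketal (5S)-hydroxy ketone F11. On longer exposure (H2 3 atm, THF/MeOH) it hydrogenolyses the ketal, and the fallback comes back to the route at 7.

**Further compounds**
F1 | step 5 | (2S,6S)-2-(3,4-dihydroxy-5-methoxyphenyl)-6-[2-(4-hydroxy-3-methoxyphenyl)ethyl]oxan-4-one | COc1cc(CC[C@H]2CC(=O)C[C@@H](c3cc(O)c(O)c(OC)c3)O2)ccc1O
F2 | step 3 | 1-(3,4-dihydroxy-5-methoxyphenyl)-7-(4-hydroxy-3-methoxyphenyl)heptane-3,5-dione | COc1cc(CCC(=O)CC(=O)CCc2cc(O)c(O)c(OC)c2)ccc1O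
F3 | step 3 | (3S,5S)-1-(3,4-dihydroxy-5-methoxyphenyl)-7-(4-hydroxy-3-methoxyphenyl)heptane-3,5-diol | COc1cc(CC[C@H](O)C[C@@H](O)CCc2cc(O)c(O)c(OC)c2)ccc1O
F4 | step 3 | 5-[(3S,5S)-3,5-dihydroxy-7-(4-hydroxy-3-methoxyphenyl)heptyl]-3-methoxycyclohexa-3,5-diene-1,2-dione | COc1cc(CC[C@H](O)C[C@@H](O)CCC2=CC(=O)C(=O)C(OC)=C2)ccc1O
F5 | step 3 | 4-[(3S,5S)-3,5-dihydroxy-7-(4-hydroxy-3-methoxyphenyl)heptylidene]-2-hydroxy-6-methoxycyclohexa-2,5-dien-1-one | COc1cc(CC[C@H](O)C[C@@H](O)CC=C2C=C(O)C(=O)C(OC)=C2)ccc1O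
F6 | step 3 | (2S,4R,6S)-2-(3,4-dihydroxy-5-methoxyphenyl)-6-[2-(4-hydroxy-3-methoxyphenyl)ethyl]oxan-4-ol | COc1cc(CC[C@H]2C[C@@H](O)C[C@@H](c3cc(O)c(O)c(OC)c3)O2)ccc1O
F7 | step 3 | (2S,4S,6S)-2-(3,4-dihydroxy-5-methoxyphenyl)-6-[2-(4-hydroxy-3-methoxyphenyl)ethyl]oxan-4-yl 4-nitrobenzoate | COc1cc(CC[C@H]2C[C@H](OC(=O)c3ccc(cc3)[N+](=O)[O-])C[C@@H](c3cc(O)c(O)c(OC)c3)O2)ccc1O
F8 | step 2 | 7-methoxy-2,2-diphenyl-1,3-benzodioxole-5-carbaldehyde | O=Cc1cc(OC)c2c(c1)OC(c1ccccc1)(c1ccccc1)O2
F9 | step 2 | (1E)-7-(4-hydroxy-3-methoxyphenyl)-1-(7-methoxy-2,2-diphenyl-1,3-benzodioxol-5-yl)hept-1-ene-3,5-dione | O=C(/C=C/c1cc(OC)c2c(c1)OC(c1ccccc1)(c1ccccc1)O2)CC(=O)CCc1ccc(O)c(OC)c1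
F10 | step 2 | (1E,5S)-5-hydroxy-7-(4-hydroxy-3-methoxyphenyl)-1-(7-methoxy-2,2-diphenyl-1,3-benzodioxol-5-yl)hept-1-en-3-one | COc1cc(CC[C@H](O)CC(=O)/C=C/c2cc(OC)c3c(c2)OC(c2ccccc2)(c2ccccc2)O3)ccc1O
F11 | step 2 | (5S)-5-hydroxy-7-(4-hydroxy-3-methoxyphenyl)-1-(7-methoxy-2,2-diphenyl-1,3-benzodioxol-5-yl)heptan-3-one | COc1cc(CC[C@H](O)CC(=O)CCc2cc(OC)c3c(c2)OC(c2ccccc2)(c2ccccc2)O3)ccc1O
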